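**Plan**
- Feature: ring A carries CO2H (C1), OMe (C2), the carbinol chain (C3), two adjacent CH (C4, C5) and the aryloxy group (C6). C1, C6, C5 and C4 map onto C3 to C6 of a 4-aryloxy-2-pyranone-3-carboxylate, and C2/C3 onto a methoxyalkyne that already holds the stereocentre.
- Retrosynthesis: remove the two allyl groups and the silyl group; cut ring A at C1–C2 and C3–C4 (cycloaddition with loss of CO2); cut the C6–O aryl ether (addition–elimination on a 4-chloropyranone); cut the pyranone at its C3–C4 acyl bond and its lactone C–O bond (diallyl malonate plus a 3-ethoxyacryloyl unit); cut the alkyne at the acetylide–carbonyl bond.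
- Forward: ring B is bought as creosol and adjusted in three steps; the pyranone ring is closed by enol lactonisation; the ether is joined; ring A is closed by the cycloaddition; two deprotections finish.
- Stereochemistry: the only stereocentre is set by asymmetric transfer hydrogenation of the methoxy ynone with the (S,S)-TsDPEN ruthenium catalyst and is carried as its silyl ether through the ring-forming step.

Key step: step 12

Remark on the chemistry: the carbinol centre of the target is (S) (OH > aryl > CH2 > H); the descriptor stays (S) in the alkyne series because the alkynyl carbon also outranks the isobutyl CH2.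

**Route**

Step 1
Reactants: 1 diallyl malonate; 2 (E)-3-ethoxyacryloyl chloride
Product: 3 diallyl 2-[(E)-3-ethoxyacryloyl]malonate
Conditions: MgCl2 (1 equiv), Et3N (2 equiv), MeCN, 0 to 25 °C; cold 1 M HCl work-up
Reagents that add atoms: none
Why: Soft enolisation of the malonate as its magnesium chelate gives clean C-acylation by the acid chloride (magnesium-mediated malonate acylation), and the acid chloride has no sp3 alpha hydrogen from which a ketene could form.

Step 2
Reactants: 3 diallyl 2-[(E)-3-ethoxyacryloyl]malonate
Product: 5 allyl 4-hydroxy-2-oxo-2H-pyran-3-carboxylate, via keto aldehyde 4 (not isolated)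
Conditions: 1 M HCl, THF, 25 °C; then TsOH·H2O (5 mol%), toluene, 80 °C
Reagents that add atoms: water, O
Why: Acid hydrolysis of the enol ether unmasks the aldehyde, whose cis-enol oxygen attacks one malonate ester in an enol lactonisation with loss of allyl alcohol, the same closure that turns acetoacetyl malonates into 6-methyl-4-hydroxy-2-pyranone-3-carboxylates.

Step 3
Reactants: 5 allyl 4-hydroxy-2-oxo-2H-pyran-3-carboxylate
Product: 6 allyl 4-chloro-2-oxo-2H-pyran-3-carboxylate
Conditions: (COCl)2 (1.3 equiv), DMF (10 mol%), CH2Cl2, 0 to 25 °C; evaporate and use at once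
Reagents that add atoms: oxalyl chloride, O=C(Cl)C(=O)Cl
Why: The 4-hydroxyl is a vinylogous carboxylic acid and is converted into the vinylogous acid chloride by the Vilsmeier chloroiminium salt, as for 4-hydroxycoumarins and cyclic 1,3-diones.

Step 4
Reactants: 7 2-methoxy-4-methylphenol (creosol)
Product: 8 2-hydroxy-3-methoxy-5-methylbenzaldehyde
Conditions: MgCl2 (1.5 equiv), Et3N (3.75 equiv), (CH2O)n (6.8 equiv), MeCN, reflux
Reagents that add atoms: paraformaldehyde (as formaldehyde), C=O
Why: Magnesium-mediated ortho-formylation (Casnati–Skattebøl reaction) delivers formaldehyde to the only free ortho position of the magnesium phenoxide, and a second formaldehyde oxidises the benzylic alkoxide to the aldehyde.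

Step 5
Reactants: 8 2-hydroxy-3-methoxy-5-methylbenzaldehyde
Product: 9 2,3-dihydroxy-5-methylbenzaldehyde
Conditions: BBr3 (2.5 equiv), CH2Cl2, −78 to 0 °C; then H2O
Reagents that add atoms: none
Why: Lewis acid-mediated aryl methyl ether cleavage (bromide attacks the methyl group of the boron-complexed ether) is standard for o-vanillin-type aldehydes and leaves the formyl group intact.

Step 6
Reactants: 9 2,3-dihydroxy-5-methylbenzaldehyde
Product: 10 3-(allyloxy)-2-hydroxy-5-methylbenzaldehyde
Conditions: NaH (2.2 equiv), DMSO, 20 °C; allyl bromide (1.0 equiv), 20 °C; 1 M HCl work-up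
Reagents that add atoms: allyl bromide, C=CCBr
Why: In the dianion the 2-phenoxide is chelated and conjugated to the formyl group and is the weaker nucleophile, so one equivalent of halide alkylates the 3-oxygen selectively (Williamson ether synthesis on a catechol dianion).

Step 7
Reactants: 6 allyl 4-chloro-2-oxo-2H-pyran-3-carboxylate; 10 3-(allyloxy)-2-hydroxy-5-methylbenzaldehyde
Product: 11 allyl 4-[2-(allyloxy)-6-formyl-4-methylphenoxy]-2-oxo-2H-pyran-3-carboxylate
Conditions: K2CO3 (1.5 equiv, dry, powdered), MeCN, 0 to 25 °C
Reagents that add atoms: none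
Why: Addition–elimination at C4 of the vinylogous acid chloride, which is activated by both the lactone and the ester carbonyl, passes through a tetrahedral intermediate that tolerates the di-ortho-substituted phenoxide, as in the substitution of 4-chlorocoumarin-3-carboxylates by phenols.

Step 8
Reactants: 12 isovaleryl chloride
Product: 13 N-methoxy-N,3-dimethylbutanamide
Conditions: MeNHOMe·HCl (1.1 equiv), pyridine (2.2 equiv), CH2Cl2, 0 to 25 °C
Reagents that add atoms: N,O-dimethylhydroxylamine hydrochloride, CNOC.Cl
Why: Simple N-acylation of the hydroxylamine by the acid chloride gives the Weinreb amide.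

Step 9
Reactants: 14 chloroacetaldehyde dimethyl acetal; 13 N-methoxy-N,3-dimethylbutanamide
Product: 16 1-methoxy-5-methylhex-1-yn-3-one, via lithium methoxyacetylide 15 (not isolated)
Conditions: LiNEt2 (3.1 equiv, from n-BuLi and Et2NH), THF, 0 °C; then 13 (0.8 equiv), −78 to −20 °C; inverse quench into cold 1 M HCl/Et2O
Reagents that add atoms: none
Why: Three equivalents of amide base effect two eliminations (methanol, then HCl) and one deprotonation to give the alkoxyacetylide, which adds only once to the amide because the chelated tetrahedral intermediate persists until the acidic quench (Weinreb ketone synthesis), and the quench also protonates the amines before they can add to the ynone.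

Step 10
Reactants: 16 1-methoxy-5-methylhex-1-yn-3-one
Product: 17 (S)-1-methoxy-5-methylhex-1-yn-3-ol
Conditions: Ru[(S,S)-TsNCH(Ph)CH(Ph)NH](p-cymene) (1 mol%, 16-electron amido complex preformed from RuCl[(S,S)-TsDPEN](p-cymene) and KOH), iPrOH (0.1 M), 25 °C
Reagents that add atoms: none
Why: Noyori-type asymmetric transfer hydrogenation of an ynone proceeds by concerted hydride and proton transfer in a six-membered transition state in which the alkyne takes the place of the aryl group of an aryl ketone, so the (S,S)-ligand should give the (S)-carbinol, and base-free neutral conditions spare the push–pull alkyne.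

Step 11
Reactants: 17 (S)-1-methoxy-5-methylhex-1-yn-3-ol
Product: 18 (S)-tert-butyl[(1-methoxy-5-methylhex-1-yn-3-yl)oxy]dimethylsilane
Conditions: TBSCl (1.3 equiv), imidazole (2.5 equiv), DMF, 0 to 25 °C; chromatography on Et3N-deactivated silica
Reagents that add atoms: tert-butyldimethylsilyl chloride, CC(C)(C)[Si](C)(C)Cl
Why: Imidazole-mediated silylation is basic throughout, so the acid-sensitive ynol ether carbinol is protected without Meyer–Schuster rearrangement and the stereocentre is not touched.

Step 12
Reactants: 11 allyl 4-[2-(allyloxy)-6-formyl-4-methylphenoxy]-2-oxo-2H-pyran-3-carboxylate; 18 (S)-tert-butyl[(1-methoxy-5-methylhex-1-yn-3-yl)oxy]dimethylsilane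
Product: 20 allyl 6-[2-(allyloxy)-6-formyl-4-methylphenoxy]-2-methoxy-3-[(S)-1-(tert-butyldimethylsilyloxy)-3-methylbutyl]benzoate, via bicyclic lactone 19 (not isolated)
Conditions: 18 (2 equiv), toluene (0.5 M), 100–110 °C, sealed tube, base-washed glassware
Reagents that add atoms: none
Why: The electron-poor diene of 11 (C3=C4–C5=C6, lowered by the C3 ester and the lactone carbonyl) and the electron-rich ynol ether 18 should combine in an asynchronous inverse-electron-demand Diels–Alder reaction, the nucleophilic carbinol-bearing alkyne carbon bonding to the electrophilic C6 and the methoxy-bearing carbon to C3, to give the 2-oxabicyclo[2.2.2]octadienone 19. Retro-[4+2] loss of CO2 from 19 then leaves the arene directly, because the dienophile is an alkyne and no elimination or oxidation is needed. The closest known reaction is the cycloaddition of 3-alkoxycarbonyl-2-pyranones with ketene acetals, ynamines and ynol ethers, which gives salicylate ethers after decarboxylation. Ring A is closed by an intermolecular [4+2] cycloaddition that forms C1–C2 and C3–C4 together, followed by cycloreversion; no stereocentre is created, the two bridgehead centres of 19 vanish on aromatisation and the silyl-protected (S)-carbinol is a spectator. The only selectivity needed is regiochemistry (OMe next to the ester), which the matched polarisation of the two partners secures, and the aryloxy group should be only a weak donor because its oxygen is shared with the formyl-substituted ring. The methyl ynol ether has no beta hydrogen for retro-ene fragmentation to a ketene and should not add to the free aryl aldehyde without acid, and the aryl allyl ether is well below its Claisen rearrangement temperature.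

Step 13
Reactants: 20 allyl 6-[2-(allyloxy)-6-formyl-4-methylphenoxy]-2-methoxy-3-[(S)-1-(tert-butyldimethylsilyloxy)-3-methylbutyl]benzoate
Product: 21 allyl 6-[2-(allyloxy)-6-formyl-4-methylphenoxy]-3-[(S)-1-hydroxy-3-methylbutyl]-2-methoxybenzoate
Conditions: TBAF/AcOH (1:1, 3 equiv), THF, 0 to 25 °C
Reagents that add atoms: none
Why: Fluoride-mediated desilylation buffered with acetic acid stays near neutral, so the allyl ester and the aldehyde are untouched and the benzylic carbinol, which is ortho to OMe and para to the aryloxy group, cannot ionise and racemise.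

Step 14
Reactants: 21 allyl 6-[2-(allyloxy)-6-formyl-4-methylphenoxy]-3-[(S)-1-hydroxy-3-methylbutyl]-2-methoxybenzoate
Product: 22 6-(2-formyl-6-hydroxy-4-methylphenoxy)-3-[(S)-1-hydroxy-3-methylbutyl]-2-methoxybenzoic acid (tenellic acid B)
Conditions: Pd(PPh3)4 (zerovalent palladium, 5 mol%), sodium p-toluenesulfinate (3 equiv), THF/MeOH, 25 °C; then cold 0.5 M HCl to pH 3, extraction into NaHCO3 and re-acidification
Reagents that add atoms: none
Why: Zerovalent palladium ionises both the allyl ester and the allyl aryl ether to π-allyl complexes (Tsuji–Trost deallylation) and the soft sulfinate traps them irreversibly as the sulfone without touching the aldehyde, so the hindered 2,6-disubstituted benzoic acid is freed without any acyl hydrolysis.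

**Compound list**
1 | diallyl malonate | C=CCOC(=O)CC(=O)OCC=C | starting material
2 | (E)-3-ethoxyacryloyl chloride | CCO/C=C/C(=O)Cl | starting material
3 | diallyl 2-[(E)-3-ethoxyacryloyl]malonate | C=CCOC(=O)C(C(=O)OCC=C)C(=O)/C=C/OCC | intermediate
4 | diallyl 2-(3-oxopropanoyl)malonate (keto aldehyde, not isolated) | C=CCOC(=O)C(C(=O)OCC=C)C(=O)CC=O | intermediate
5 | allyl 4-hydroxy-2-oxo-2H-pyran-3-carboxylate | C=CCOC(=O)c1c(O)ccoc1=O | intermediate
6 | allyl 4-chloro-2-oxo-2H-pyran-3-carboxylate | C=CCOC(=O)c1c(Cl)ccoc1=O | intermediate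
7 | 2-methoxy-4-methylphenol (creosol) | COc1cc(C)ccc1O | starting material
8 | 2-hydroxy-3-methoxy-5-methylbenzaldehyde | COc1cc(C)cc(C=O)c1O | intermediate
9 | 2,3-dihydroxy-5-methylbenzaldehyde | Cc1cc(O)c(O)c(C=O)c1 | intermediate
10 | 3-(allyloxy)-2-hydroxy-5-methylbenzaldehyde | C=CCOc1cc(C)cc(C=O)c1O | intermediate
11 | allyl 4-[2-(allyloxy)-6-formyl-4-methylphenoxy]-2-oxo-2H-pyran-3-carboxylate | C=CCOC(=O)c1c(Oc2c(OCC=C)cc(C)cc2C=O)ccoc1=O | intermediate
12 | isovaleryl chloride | CC(C)CC(=O)Cl | starting material
13 | N-methoxy-N,3-dimethylbutanamide | CC(C)CC(=O)N(C)OC | intermediate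
14 | chloroacetaldehyde dimethyl acetal | COC(CCl)OC | starting material
15 | lithium methoxyacetylide (not isolated) | [Li]C#COC | intermediate
16 | 1-methoxy-5-methylhex-1-yn-3-one | COC#CC(=O)CC(C)C | intermediate
17 | (S)-1-methoxy-5-methylhex-1-yn-3-ol | COC#C[C@@H](O)CC(C)C | intermediate
18 | (S)-tert-butyl[(1-methoxy-5-methylhex-1-yn-3-yl)oxy]dimethylsilane | COC#C[C@@H](O[Si](C)(C)C(C)(C)C)CC(C)C | intermediate
19 | allyl 5-[2-(allyloxy)-6-formyl-4-methylphenoxy]-7-[(S)-1-(tert-butyldimethylsilyloxy)-3-methylbutyl]-8-methoxy-3-oxo-2-oxabicyclo[2.2.2]octa-5,7-diene-4-carboxylate (both bridgehead diastereomers, not isolated) | C=CCOC(=O)C12C(Oc3c(OCC=C)cc(C)cc3C=O)=CC(OC1=O)C(=C2OC)[C@@H](O[Si](C)(C)C(C)(C)C)CC(C)C | intermediate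
20 | allyl 6-[2-(allyloxy)-6-formyl-4-methylphenoxy]-2-methoxy-3-[(S)-1-(tert-butyldimethylsilyloxy)-3-methylbutyl]benzoate | C=CCOC(=O)c1c(OC)c([C@@H](O[Si](C)(C)C(C)(C)C)CC(C)C)ccc1Oc1c(OCC=C)cc(C)cc1C=O | intermediate
21 | allyl 6-[2-(allyloxy)-6-formyl-4-methylphenoxy]-3-[(S)-1-hydroxy-3-methylbutyl]-2-methoxybenzoate | C=CCOC(=O)c1c(OC)c([C@@H](O)CC(C)C)ccc1Oc1c(OCC=C)cc(C)cc1C=O | intermediate
22 | 6-(2-formyl-6-hydroxy-4-methylphenoxy)-3-[(S)-1-hydroxy-3-methylbutyl]-2-methoxybenzoic acid (tenellic acid B) | COc1c([C@@H](O)CC(C)C)ccc(Oc2c(O)cc(C)cc2C=O)c1C(=O)O | target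

**Count**
Total steps: 14. Longest linear sequence: 7 steps (steps 1, 2, 3, 7, 12, 13, 14; the creosol branch 4, 5, 6, 7, 12, 13, 14 and the alkyne branch 8, 9, 10, 11, 12, 13, 14 are equally long).

**Steps most likely to fail**

Step 12. The cycloaddition may be too slow because the 4-aryloxy group raises the diene LUMO, so that thermal oligomerisation of the ynol ether or its acid-traced addition to the aldehyde competes. The fallback sets out from 18 and 11 and returns at 20, replacing the alkyne by a far more nucleophilic ketene acetal. Mild hydration of 18 (TsOH·H2O cat., wet THF, 0 °C) should give methyl (S)-3-(tert-butyldimethylsilyloxy)-5-methylhexanoate F1. Enolisation with in-situ silylation (LDA, TMSCl, THF, −78 °C) should give the silyl ketene acetal tert-butyl{[(S)-1-methoxy-5-methyl-1-(trimethylsilyloxy)hex-1-en-3-yl]oxy}dimethylsilane F2. F2 and 11 in toluene at 25–80 °C should undergo the same C6/C3 bond formation and lose CO2. Aromatisation by loss of methanol and hydrolytic work-up (KF, MeOH) of the aryl silyl ether should give allyl 6-[2-(allyloxy)-6-formyl-4-methylphenoxy]-2-hydroxy-3-[(S)-1-(tert-butyldimethylsilyloxy)-3-methylbutyl]benzoate F3. Methylation (MeI, K2CO3, DMF, 25 °C) converts F3 into 20; any material that aromatises by loss of the silanol instead is 20 already.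

Step 10. Hydride transfer to the donor-stabilised carbonyl may stay incomplete under reversible isopropanol conditions, and the alcohol may add to the push–pull alkyne, with erosion of conversion and enantioselectivity. The fallback sets out from 14 (through acetylide 15), avoids the ynone and returns at 17. Acetylide 15 is added to isovaleraldehyde (THF, −78 °C) to give racemic 1-methoxy-5-methylhex-1-yn-3-ol F4. F4 is esterified with (S)-O-methylmandelic acid (DCC, DMAP cat., CH2Cl2, 0 °C) and the diastereomers are separated by chromatography. This gives (S)-1-methoxy-5-methylhex-1-yn-3-yl (S)-2-methoxy-2-phenylacetate F5, and the ester of the (R)-alcohol, (R)-1-methoxy-5-methylhex-1-yn-3-yl (S)-2-methoxy-2-phenylacetate F6, is discarded. The configuration is assigned by the usual O-methylmandelate NMR correlation, and methanolysis of F5 (K2CO3, MeOH, 0 °C) gives 17.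

Step 7. The hindered, hydrogen-bonded phenoxide may attack C6 or the lactone carbonyl and open the ring, or the vinylogous acid chloride may hydrolyse before substitution. The fallback sets out from 3 and 10 and returns at 11, forming the ether before the pyranone ring exists. The enol of 3 is chlorinated (POCl3, Bu3N, toluene, 60 °C) to diallyl 2-[(E)-1-chloro-3-ethoxyallylidene]malonate F7. Addition–elimination with 10 (K2CO3, MeCN, 25 °C) should give diallyl 2-{(E)-1-[2-(allyloxy)-6-formyl-4-methylphenoxy]-3-ethoxyallylidene}malonate F8. Enol ether hydrolysis and enol lactonisation of F8 (1 M HCl/THF, then TsOH cat., toluene, 80 °C) close the pyranone to 11.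

**Further compounds**
F1 | step 12 | methyl (S)-3-(tert-butyldimethylsilyloxy)-5-methylhexanoate | COC(=O)C[C@@H](O[Si](C)(C)C(C)(C)C)CC(C)C
F2 | step 12 | tert-butyl{[(S)-1-methoxy-5-methyl-1-(trimethylsilyloxy)hex-1-en-3-yl]oxy}dimethylsilane (E/Z mixture) | COC(O[Si](C)(C)C)=C[C@@H](O[Si](C)(C)C(C)(C)C)CC(C)C
F3 | step 12 | allyl 6-[2-(allyloxy)-6-formyl-4-methylphenoxy]-2-hydroxy-3-[(S)-1-(tert-butyldimethylsilyloxy)-3-methylbutyl]benzoate | C=CCOC(=O)c1c(O)c([C@@H](O[Si](C)(C)C(C)(C)C)CC(C)C)ccc1Oc1c(OCC=C)cc(C)cc1C=O
F4 | step 10 | racemic 1-methoxy-5-methylhex-1-yn-3-ol | COC#CC(O)CC(C)C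
F5 | step 10 | (S)-1-methoxy-5-methylhex-1-yn-3-yl (S)-2-methoxy-2-phenylacetate | COC#C[C@@H](OC(=O)[C@@H](OC)c1ccccc1)CC(C)C
F6 | step 10 | (R)-1-methoxy-5-methylhex-1-yn-3-yl (S)-2-methoxy-2-phenylacetate | COC#C[C@H](OC(=O)[C@@H](OC)c1ccccc1)CC(C)C
F7 | step 7 | diallyl 2-[(E)-1-chloro-3-ethoxyallylidene]malonate | C=CCOC(=O)C(C(=O)OCC=C)=C(Cl)/C=C/OCC
F8 | step 7 | diallyl 2-{(E)-1-[2-(allyloxy)-6-formyl-4-methylphenoxy]-3-ethoxyallylidene}malonate | C=CCOC(=O)C(C(=O)OCC=C)=C(Oc1c(OCC=C)cc(C)cc1C=O)/C=C/OCC
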